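**Retrosynthetic overview**

1. The target comes from its tri-O-benzyl ether by hydrogenolysis. The O3 acetate is put on a (2R,3R)-3-hydroxyflavanone, whose C3–O bond is made by Rubottom oxidation of a C3=C4 silyl enol ether on the face opposite the C2 aryl group.
2. That (2S)-silyl enol ether comes from an enantioselective copper hydride 1,4-hydrosilylation of a flavone, which sets C2. The C5 benzyloxy group of the flavone replaces a fluoride by SNAr.
3. Key disconnection: ring C of the 5-fluoroflavone is opened at O1–C8a and C3–C4. This gives 2,6-difluoro-4-methoxybenzoyl chloride (ring A with C4) and the lithium enolate of 3,4-bis(benzyloxy)acetophenone (ring B with O1–C2–C3). In the forward direction, Claisen C-acylation and SNAr ring closure follow each other in one flask.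
4. Enabling feature: O1–C2–C3 is a ketone enolate whose two nucleophilic ends are O1 and C3, and C4 and C8a are 1,3-related electrophiles on ring A, the C4 carbonyl activating the ortho C8a–F bond. C5 and C8a are both oxygenated in the target, so the symmetric difluoride gives the same product whichever fluorine leaves.
5. Ring order: rings A and B are bought; ring C is formed in the key step.

Key step: step 2

Assumption: both starting materials are taken as commercially available; the sense of induction written for (S)-DTBM-SEGPHOS in step 4 is an expectation by analogy with β-aryl enones, and the (R)-ligand is used instead if a test run shows hydride delivery to the opposite face.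

**Route**

Step 1
Reactants: 1 2,6-difluoro-4-methoxybenzoic acid
Product: 2 2,6-difluoro-4-methoxybenzoyl chloride
Conditions: (COCl)2 (1.3 equiv), DMF (cat.), CH2Cl2, 0 °C → rt; concentrate, use crude
Reagents that add atoms: oxalyl chloride, ClC(=O)C(Cl)=O
Why: Acid chloride formation through the chloroiminium species from DMF and oxalyl chloride is standard for hindered benzoic acids and touches neither the aryl fluorides nor the methyl ether.

Step 2
Reactants: 3 1-[3,4-bis(benzyloxy)phenyl]ethan-1-one; 2 2,6-difluoro-4-methoxybenzoyl chloride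
Product: 6 2-[3,4-bis(benzyloxy)phenyl]-5-fluoro-7-methoxy-4H-chromen-4-one, via lithium enolate 4 (not isolated), via lithium diketonate 5 (not isolated)
Conditions: LiN(SiMe3)2 (2.2 equiv), THF, −78 °C; add 2, −78 → 0 °C; then add DMF, remove THF, 90 °C
Reagents that add atoms: none
Why: Deprotonation of 3 gives lithium enolate 4, whose carbon (the future C3) attacks acid chloride 2 in a Claisen-type C-acylation (C3–C4), and the second equivalent of base converts the β-diketone at once into the chelated lithium Z-diketonate 5, which stops further acylation; on heating in DMF the oxygen on the future C2 adds to C8a of ring A and fluoride leaves through a Meisenheimer intermediate (SNAr, O1–C8a). The closest known reaction type is the one-flask synthesis of chromones, flavones and 4-quinolones from 2-halobenzoyl chlorides and ketone enolates or enamines. Ring C closes by a 6-exo-trig addition–elimination of the enolate oxygen on the aromatic carbon, the only closure possible because attack through C3 would need a four-membered ring. No stereocentre is formed: C2 and C3 appear as the C2=C3 double bond, a temporary oxidation level from which steps 4 and 5 set both centres. The step needs C- over O-acylation and a single ring closure: the lithium counter-ion in THF at low temperature favours C-acylation and any enol ester is transacylated by remaining enolate, the two fluorines of ring A are equivalent so either displacement gives the same flavone, and the C4 carbonyl and the second fluorine activate C8a.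

Step 3
Reactants: 6 2-[3,4-bis(benzyloxy)phenyl]-5-fluoro-7-methoxy-4H-chromen-4-one
Product: 7 5-(benzyloxy)-2-[3,4-bis(benzyloxy)phenyl]-7-methoxy-4H-chromen-4-one
Conditions: BnOH (1.5 equiv), NaH (1.5 equiv), THF–DMF, 0 → 60 °C
Reagents that add atoms: benzyl alcohol, OCc1ccccc1
Why: Nucleophilic aromatic substitution: the C5 fluorine is ortho to the C4 carbonyl, so benzyl oxide should add at C5 and expel fluoride, while the C7 methyl ether is no leaving group and any addition of the alkoxide to C2 of the pyranone is reversible.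

Step 4
Reactants: 7 5-(benzyloxy)-2-[3,4-bis(benzyloxy)phenyl]-7-methoxy-4H-chromen-4-one
Product: 8 {[(2S)-5-(benzyloxy)-2-[3,4-bis(benzyloxy)phenyl]-7-methoxy-2H-chromen-4-yl]oxy}diethoxy(methyl)silane
Conditions: Cu(OAc)2 (5 mol %), (S)-DTBM-SEGPHOS (5.5 mol %), (EtO)2MeSiH (3 equiv), toluene, 0 °C → rt, no proton source; volatiles removed, filtered through neutral Al2O3 under argon, used crude
Reagents that add atoms: diethoxy(methyl)silane, CCO[SiH](C)OCC
Why: Copper hydride catalysed asymmetric conjugate reduction (1,4-hydrosilylation): the bisphosphine-ligated copper hydride should deliver hydride to the Re face of C2 of the chromone enone to give the 2S centre, and σ-bond metathesis of the copper enolate with the silane releases the silyl enol ether, which cannot be reduced further.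

Step 5
Reactants: 8 {[(2S)-5-(benzyloxy)-2-[3,4-bis(benzyloxy)phenyl]-7-methoxy-2H-chromen-4-yl]oxy}diethoxy(methyl)silane
Product: 10 (2R,3R)-5-(benzyloxy)-2-[3,4-bis(benzyloxy)phenyl]-3-hydroxy-7-methoxy-2,3-dihydro-4H-chromen-4-one, via silyloxy epoxide 9 (not isolated)
Conditions: dimethyldioxirane (1.2 equiv), acetone–CH2Cl2, −40 → 0 °C; then aq. citric acid, THF, 0 °C
Reagents that add atoms: dimethyldioxirane, CC1(C)OO1
Why: Rubottom oxidation: the neutral dioxirane should epoxidise the electron-rich C3=C4 enol ether on the face opposite the C2 aryl group, and hydrolysis of silyloxy epoxide 9 gives the α-hydroxy ketone with the C3 hydroxyl trans to the aryl group (3R), without ever forming a flavanone enolate that could open ring C and racemise C2.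

Step 6
Reactants: 10 (2R,3R)-5-(benzyloxy)-2-[3,4-bis(benzyloxy)phenyl]-3-hydroxy-7-methoxy-2,3-dihydro-4H-chromen-4-one
Product: 11 (2R,3R)-5-(benzyloxy)-2-[3,4-bis(benzyloxy)phenyl]-7-methoxy-4-oxo-3,4-dihydro-2H-chromen-3-yl acetate
Conditions: Ac2O (1.5 equiv), pyridine, 4-(dimethylamino)pyridine (cat.), CH2Cl2, 0 °C
Reagents that add atoms: acetic anhydride, CC(=O)OC(C)=O
Why: Acylation with nucleophilic catalysis of the only free hydroxyl under weakly basic conditions should leave C3 and ring C untouched, and the trans arrangement is also the thermodynamically preferred one.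

Step 7
Reactants: 11 (2R,3R)-5-(benzyloxy)-2-[3,4-bis(benzyloxy)phenyl]-7-methoxy-4-oxo-3,4-dihydro-2H-chromen-3-yl acetate
Product: 12 (2R,3R)-2-(3,4-dihydroxyphenyl)-5-hydroxy-7-methoxy-4-oxo-3,4-dihydro-2H-chromen-3-yl acetate (3-O-acetylpadmatin)
Conditions: H2 (1 atm), Pd/C (10 wt % Pd), EtOAc–THF, rt
Reagents that add atoms: none
Why: Hydrogenolysis of the three benzyl aryl ethers over palladium should leave the acetate, the methyl ether and the aryl ketone intact and does not involve C2 or C3.

**Compound list**

1 | 2,6-difluoro-4-methoxybenzoic acid | COc1cc(F)c(C(=O)O)c(F)c1 | starting material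
2 | 2,6-difluoro-4-methoxybenzoyl chloride | COc1cc(F)c(C(=O)Cl)c(F)c1 | intermediate
3 | 1-[3,4-bis(benzyloxy)phenyl]ethan-1-one | CC(=O)c1ccc(OCc2ccccc2)c(OCc2ccccc2)c1 | starting material
4 | lithium 1-[3,4-bis(benzyloxy)phenyl]ethen-1-olate | C=C(O[Li])c1ccc(OCc2ccccc2)c(OCc2ccccc2)c1 | intermediate
5 | lithium (Z)-1-[3,4-bis(benzyloxy)phenyl]-3-(2,6-difluoro-4-methoxyphenyl)-3-oxoprop-1-en-1-olate | COc1cc(F)c(C(=O)/C=C(\O[Li])c2ccc(OCc3ccccc3)c(OCc3ccccc3)c2)c(F)c1 | intermediate
6 | 2-[3,4-bis(benzyloxy)phenyl]-5-fluoro-7-methoxy-4H-chromen-4-one | COc1cc(F)c2c(c1)OC(c1ccc(OCc3ccccc3)c(OCc3ccccc3)c1)=CC2=O | intermediate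
7 | 5-(benzyloxy)-2-[3,4-bis(benzyloxy)phenyl]-7-methoxy-4H-chromen-4-one | COc1cc(OCc3ccccc3)c2c(c1)OC(c1ccc(OCc3ccccc3)c(OCc3ccccc3)c1)=CC2=O | intermediate
8 | {[(2S)-5-(benzyloxy)-2-[3,4-bis(benzyloxy)phenyl]-7-methoxy-2H-chromen-4-yl]oxy}diethoxy(methyl)silane | COc1cc(OCc3ccccc3)c2c(c1)O[C@H](c1ccc(OCc3ccccc3)c(OCc3ccccc3)c1)C=C2O[Si](C)(OCC)OCC | intermediate
9 | (2R,3R,4R)-5-(benzyloxy)-2-[3,4-bis(benzyloxy)phenyl]-4-{[diethoxy(methyl)silyl]oxy}-3,4-epoxy-7-methoxy-3,4-dihydro-2H-chromene (epoxide oxygen trans to the C2 aryl group) | COc1cc(OCc3ccccc3)c2c(c1)O[C@H](c1ccc(OCc3ccccc3)c(OCc3ccccc3)c1)[C@H]4O[C@@]24O[Si](C)(OCC)OCC | intermediate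
10 | (2R,3R)-5-(benzyloxy)-2-[3,4-bis(benzyloxy)phenyl]-3-hydroxy-7-methoxy-2,3-dihydro-4H-chromen-4-one | COc1cc(OCc3ccccc3)c2c(c1)O[C@H](c1ccc(OCc3ccccc3)c(OCc3ccccc3)c1)[C@@H](O)C2=O | intermediate
11 | (2R,3R)-5-(benzyloxy)-2-[3,4-bis(benzyloxy)phenyl]-7-methoxy-4-oxo-3,4-dihydro-2H-chromen-3-yl acetate | COc1cc(OCc3ccccc3)c2c(c1)O[C@H](c1ccc(OCc3ccccc3)c(OCc3ccccc3)c1)[C@@H](OC(C)=O)C2=O | intermediate
12 | (2R,3R)-2-(3,4-dihydroxyphenyl)-5-hydroxy-7-methoxy-4-oxo-3,4-dihydro-2H-chromen-3-yl acetate (3-O-acetylpadmatin) | COc1cc(O)c2c(c1)O[C@H](c1ccc(O)c(O)c1)[C@@H](OC(C)=O)C2=O | target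

**Step count and risks**

Total step count: 7. Longest linear sequence: 7 steps (1 to 12); ketone 3 enters at step 2.

Steps most likely to fail:

1. Step 4. Hydride transfer to the electron-rich, β-oxygenated enone may be slow, reduction may go 1,2 at the carbonyl, or the two faces of C2 may be poorly distinguished. The fallback sets out from 7 and separates reduction from enol ether formation. Asymmetric hydrogenation of the pyranone ring with a chiral ruthenium N-heterocyclic carbene catalyst (Ru(cod)(2-methylallyl)2, 1,3-bis[1-(naphthalen-1-yl)ethyl]-4,5-dihydroimidazolium tetrafluoroborate as a single enantiomer, KOt-Bu, H2) should give (2S,4S)-5-(benzyloxy)-2-[3,4-bis(benzyloxy)phenyl]-7-methoxy-3,4-dihydro-2H-chromen-4-ol F1. Oxidation with Dess–Martin periodinane gives (2S)-5-(benzyloxy)-2-[3,4-bis(benzyloxy)phenyl]-7-methoxy-2,3-dihydro-4H-chromen-4-one F2. LiN(SiMe3)2 with Me3SiCl present (−78 °C) gives the trimethylsilyl enol ether F3. Dimethyldioxirane oxidation as in step 5, through the trimethylsilyloxy epoxide F4, brings the material back to the route at 10.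

2. Step 5. The moisture-sensitive silyl group may be lost before oxidation, or the oxidant may attack both faces of the enol ether. The fallback sets out from 8 and replaces epoxidation–rearrangement by direct transfer of an acetoxy group: Pb(OAc)4 in CH2Cl2 at low temperature (α-acetoxylation of a silyl enol ether, again expected anti to the C2 aryl group) should give acetate 11 directly, so that step 6 is not needed; this fallback makes no new compound (F0).

3. Step 3. Benzyl oxide may add to C2 of the pyranone and open ring C instead of substituting at C5, or substitution may stay incomplete. The fallback sets out from 1 and moves the substitution ahead of the annulation. BnOH/NaH in DMF on the sodium carboxylate should give 2-(benzyloxy)-6-fluoro-4-methoxybenzoic acid F5, and oxalyl chloride with catalytic DMF gives 2-(benzyloxy)-6-fluoro-4-methoxybenzoyl chloride F6. The conditions of step 2 with ketone 3 (through enolate 4 and the lithium diketonate F7) then close ring C on the remaining fluorine and come back to the route at 7.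

**Further compounds**

F1 | step 4 | (2S,4S)-5-(benzyloxy)-2-[3,4-bis(benzyloxy)phenyl]-7-methoxy-3,4-dihydro-2H-chromen-4-ol | COc1cc(OCc3ccccc3)c2c(c1)O[C@H](c1ccc(OCc3ccccc3)c(OCc3ccccc3)c1)C[C@@H]2O
F2 | step 4 | (2S)-5-(benzyloxy)-2-[3,4-bis(benzyloxy)phenyl]-7-methoxy-2,3-dihydro-4H-chromen-4-one | COc1cc(OCc3ccccc3)c2c(c1)O[C@H](c1ccc(OCc3ccccc3)c(OCc3ccccc3)c1)CC2=O
F3 | step 4 | {[(2S)-5-(benzyloxy)-2-[3,4-bis(benzyloxy)phenyl]-7-methoxy-2H-chromen-4-yl]oxy}trimethylsilane | COc1cc(OCc3ccccc3)c2c(c1)O[C@H](c1ccc(OCc3ccccc3)c(OCc3ccccc3)c1)C=C2O[Si](C)(C)C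
F4 | step 4 | (2R,3R,4R)-5-(benzyloxy)-2-[3,4-bis(benzyloxy)phenyl]-3,4-epoxy-7-methoxy-4-[(trimethylsilyl)oxy]-3,4-dihydro-2H-chromene | COc1cc(OCc3ccccc3)c2c(c1)O[C@H](c1ccc(OCc3ccccc3)c(OCc3ccccc3)c1)[C@H]4O[C@@]24O[Si](C)(C)C
F0 | step 5 | none | none
F5 | step 3 | 2-(benzyloxy)-6-fluoro-4-methoxybenzoic acid | COc1cc(F)c(C(=O)O)c(OCc2ccccc2)c1
F6 | step 3 | 2-(benzyloxy)-6-fluoro-4-methoxybenzoyl chloride | COc1cc(F)c(C(=O)Cl)c(OCc2ccccc2)c1
F7 | step 3 | lithium (Z)-3-[2-(benzyloxy)-6-fluoro-4-methoxyphenyl]-1-[3,4-bis(benzyloxy)phenyl]-3-oxoprop-1-en-1-olate | COc1cc(F)c(C(=O)/C=C(\O[Li])c2ccc(OCc3ccccc3)c(OCc3ccccc3)c2)c(OCc2ccccc2)c1
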